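Take the ratio of the charges first: alder carries 2.24 times the starting material of maple, yet at 25.0 min their target readings stand at 11.0 % and 11.6 %, apart by 0.6 percentage points where one reading scatters by 0.5 points. So read both runs as one percentage curve, and put the flask, charged between them, on that curve. Maple, alder and the flask share a saturation c(gas) of 19 mM.

| setting | maple | alder | flask |
|---|---|---|---|
| starting material | 0.037 M (fed, over 30 min) | 0.083 M (fed, over 30 min) | 0.055 M (fed, over 30 min) |
| gas | 19 mM (held) | 19 mM (held) | 19 mM (held) |
| remark | run made earlier; the fed solution adds 1.0 times the starting volume | run made earlier; the fed solution adds 1.0 times the starting volume | the fed solution adds 1.0 times the starting volume |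
| time |  |  | 40 min |

| run | time / min | target / % |
|---|---|---|
| maple | 3.00 | 0 |
| maple | 6.00 | 0.7 |
| maple | 10.0 | 1.2 |
| maple | 15.0 | 4.5 |
| maple | 20.0 | 7.4 |
| maple | 25.0 | 11.0 |
| alder | 3.00 | 0 |
| alder | 6.00 | 0.5 |
| alder | 10.0 | 2.0 |
| alder | 15.0 | 4.0 |
| alder | 20.0 | 7.7 |
| alder | 25.0 | 11.6 |

(standard deviation of a reading: 0.5 percentage points)

- charges are per starting volume, the dose included; the dosed solution carries all of it
- the earlier runs were read with a standard deviation of 0.5 percentage points
- at the start none of the gas is in solution
- percentages count the whole charge, also what has not yet gone in

- amount of target in percent of the starting material charged, at 2.0 min, 10 min and 40 min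

Keep a ledger of the starting material in shares of the charge: not yet fed, fed but unconverted (the fraction left), and target. Strike the balance for the earlier runs at 22.5 min, the middle of their last interval. There 75.0 % has gone in and the mean target is 9.43 %, so the fraction left is 65.6 %. Target grows there by 0.00750 min⁻¹ of the charge. Divide the two: 0.0114 min⁻¹ is the turnover constant, the share of the fraction left that becomes target each minute, a pseudo-first-order constant read from readings.

Now run the flask's ledger: each minute add the feed share and take that constant's share of the fraction left. Target comes to 0.0757 % at 2.0 min and 1.84 % at 10 min. At the end of the feed, 30 min, the fraction left is 84.6 %. Decay it over the remaining 10.0 min to 75.5 %, and the books close with target at 24.5 % at 40 min.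

The forecast, that the flask should “follow the same percentage curve”, gave 0.05 %, 1.8 % and 25 %, lower than my figure at the first time and higher at the last.

The flask gives 0.00886 %, 1.58 % and 20.6 %, with over-reaction product at 15.0 % at 40.0 min.

    partner + target → over-reaction product (k = 0.0490 L mol⁻¹ s⁻¹)
    gas ⇌ partner, rate k2*(csat - [partner]) (kL = 0.00330 s⁻¹)
    starting material ⇌ dormant form (K = 0.420, k = 0.00170 s⁻¹)
    partner + intermediate → target (k = 0.260 L mol⁻¹ s⁻¹)
    starting material → intermediate (k = 5.00 × 10⁻⁴ s⁻¹)

Put the turnover constant to work once more on this flask. Start from the flask at 30.0 min, with target at 14.4 % and starting material, intermediate and dormant form together at 78.8 % of the charge. Take the constant's share of that fraction left over 10.0 min, add it to target, and target comes to 22.9 % at 40.0 min, where the flask holds 20.6 %.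

The data are calculated with constants of no real substance; noise was put on by code.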